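**Retrosynthetic overview** (benzofuran numbering: O1, C2, C3, C3a, C4–C7, C7a)

1. Target ⇒ nickel-catalysed [2+2+2] cycloaddition of a chiral 1,6-diyne (ynol ether plus terminal alkyne) with allyl(methoxy)ketene, forming C7–C6, C4–C5 and C3a–C7a; C5 is set by the chiral ligand.
2. Diyne ⇒ anti-homopropargylic alcohol + trichloroethylene (alkynyl ether synthesis).
3. Alcohol ⇒ 3,4-dimethoxybenzaldehyde + (S)-but-3-yn-2-yl mesylate (allenylzinc addition sets C2 and C3).
4. Ketene ⇒ 2-methoxypent-4-enoyl chloride ⇐ methoxyacetic acid + allyl bromide.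
5. Ring order: aryl ring A is bought; the dihydrofuran (ring B) and the cyclohexadienone (ring C) close together in the last step.

Assumption: (S)-but-3-yn-2-ol, 3,4-dimethoxybenzaldehyde, methoxyacetic acid and LDA solution are bought; the enantiomer of DIOP that favours the 5S epimer is used in step 6, and the sense of induction must be confirmed on the first run.

**Step 1**
Reactants: 1 (S)-but-3-yn-2-ol
Product: 2 (S)-but-3-yn-2-yl methanesulfonate
Conditions: MsCl, Et3N, CH2Cl2, −78 → 0 °C
Reagents that add atoms: methanesulfonyl chloride, CS(=O)(=O)Cl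
Why: Plain O-sulfonylation (mesylation) of a secondary propargylic alcohol; the C–O bond at the stereocentre is not touched, so the S configuration is kept.

**Step 2**
Reactants: 2 (S)-but-3-yn-2-yl methanesulfonate; 3 3,4-dimethoxybenzaldehyde
Product: 5 (1R,2R)-1-(3,4-dimethoxyphenyl)-2-methylbut-3-yn-1-ol, via allenylzinc reagent 4 (not isolated)
Conditions: Pd(OAc)2 (5 mol %), PPh3 (5 mol %), Et2Zn (3 equiv), THF, −78 → −20 °C; aq NH4Cl
Reagents that add atoms: diethylzinc, CC[Zn]CC (zinc and ethyl stay only in 4; none in 5)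
Why: Marshall propargylation: zerovalent palladium opens the mesylate by anti SN2' oxidative addition, transmetalation gives the configurationally defined allenylzinc 4, and this adds to the aldehyde by SE2' through a cyclic transition state with aryl anti to methyl, so centre-to-axis-to-centre chirality transfer sets C2 (R) and C3 (R) as the anti pair (about 9:1 anti:syn expected for an aryl aldehyde, minor isomer removed by chromatography).

**Step 3**
Reactants: 5 (1R,2R)-1-(3,4-dimethoxyphenyl)-2-methylbut-3-yn-1-ol
Product: 8 4-[(1R,2R)-1-(ethynyloxy)-2-methylbut-3-yn-1-yl]-1,2-dimethoxybenzene, via dichlorovinyl ether 6 (not isolated), via dilithio diyne 7 (not isolated)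
Conditions: KH (1.1 equiv), THF, 0 °C; Cl2C=CHCl, −50 °C → rt; n-BuLi (3.3 equiv), −78 → −40 °C; MeOH, −78 °C; kept below 30 °C and used at once
Reagents that add atoms: trichloroethylene, ClC=C(Cl)Cl; n-butyllithium, [Li]CCCC (lithium only in 7)
Why: Greene alkynyl ether synthesis: the potassium alkoxide adds to dichloroacetylene formed from trichloroethylene to give the (E)-dichlorovinyl ether, n-BuLi then effects dehydrochlorination and lithium–chlorine exchange (the third equivalent covers the terminal alkyne) and methanol protonates both acetylides; the stereocentres are not involved.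

**Step 4**
Reactants: 9 methoxyacetic acid
Product: 11 2-methoxypent-4-enoic acid (racemic), via dilithium enediolate 10 (not isolated)
Conditions: LDA (2.2 equiv), THF, −78 → 0 °C; allyl bromide, −78 °C → rt; 1 M HCl
Reagents that add atoms: allyl bromide, C=CCBr; lithium diisopropylamide, [Li]N(C(C)C)C(C)C (lithium only in 10)
Why: Alkylation of a carboxylic acid dianion with a reactive allylic halide; the new stereocentre is racemic and irrelevant because it becomes the sp2 ketene carbon.

**Step 5**
Reactants: 11 2-methoxypent-4-enoic acid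
Product: 12 2-methoxypent-4-enoyl chloride (racemic)
Conditions: (COCl)2, DMF (cat.), CH2Cl2, 0 °C → rt; bulb-to-bulb distillation
Reagents that add atoms: oxalyl chloride, O=C(Cl)C(=O)Cl
Why: DMF-catalysed acid chloride formation (Vilsmeier-type activation) under conditions that leave the methyl ether and the terminal alkene untouched.

**Step 6**
Reactants: 8 4-[(1R,2R)-1-(ethynyloxy)-2-methylbut-3-yn-1-yl]-1,2-dimethoxybenzene; 12 2-methoxypent-4-enoyl chloride
Product: 14 (2R,3R,5S)-5-allyl-2-(3,4-dimethoxyphenyl)-5-methoxy-3-methyl-2,3-dihydro-1-benzofuran-6(5H)-one, via allyl(methoxy)ketene 13 (not isolated)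
Conditions: 12 (1.5 equiv), Et3N, toluene, −78 → −20 °C, cold cannula filtration; ketene solution added over 4 h to 8, Ni(cod)2 (10 mol %), DIOP (12 mol %, the enantiomer that delivers 14), toluene, 25 °C
Reagents that add atoms: none
Why: Proposed new method: dehydrochlorination of 12 gives ketene 13, zerovalent nickel/diphosphine couples the two alkynes of 8 oxidatively to a nickelacyclopentadiene that already holds the dihydrofuran, the ketene C=C inserts with its electrophilic carbonyl carbon bonding to the nucleophilic β-carbon of the ynol ether (C7), and C(sp3)–C(sp2) reductive elimination to C4 closes the dienone, so both rings and the C5 quaternary centre arise in one [2+2+2] cycloaddition; the closest known reaction type is the nickel/diphosphine-catalysed [2+2+2] cycloaddition of 1,6-diynes with disubstituted ketenes to 6,6-disubstituted cyclohexa-2,4-dienones, together with cyclotrimerisations of ynamide- and ynol-ether-tethered diynes; C2 and C3 pass through unchanged and C5 (S) is set by the chiral diphosphine, the 5R epimer and any regioisomer being removed by chromatography.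

**Compound list**

1 | (S)-but-3-yn-2-ol | C[C@H](O)C#C | starting material
2 | (S)-but-3-yn-2-yl methanesulfonate | C[C@H](OS(C)(=O)=O)C#C | intermediate
3 | 3,4-dimethoxybenzaldehyde | COc1ccc(C=O)cc1OC | starting material
4 | ethyl[(aR)-buta-1,2-dien-1-yl]zinc | [H]C(C)=[C@@]=C([H])[Zn]CC | intermediate (not isolated)
5 | (1R,2R)-1-(3,4-dimethoxyphenyl)-2-methylbut-3-yn-1-ol | O[C@@H](c1ccc(OC)c(OC)c1)[C@@H](C#C)C | intermediate
6 | 4-[(1R,2R)-1-{[(E)-1,2-dichloroethenyl]oxy}-2-methylbut-3-yn-1-yl]-1,2-dimethoxybenzene | Cl/C=C(/Cl)O[C@@H](c1ccc(OC)c(OC)c1)[C@@H](C#C)C | intermediate (not isolated)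
7 | dilithio derivative of 8 (both alkyne termini lithiated) | [Li]C#CO[C@@H](c1ccc(OC)c(OC)c1)[C@@H](C#C[Li])C | intermediate (not isolated)
8 | 4-[(1R,2R)-1-(ethynyloxy)-2-methylbut-3-yn-1-yl]-1,2-dimethoxybenzene | C#CO[C@@H](c1ccc(OC)c(OC)c1)[C@@H](C#C)C | intermediate
9 | methoxyacetic acid | COCC(=O)O | starting material
10 | dilithium 2-methoxyethene-1,1-diolate | [Li+].[Li+].COC=C([O-])[O-] | intermediate (not isolated)
11 | 2-methoxypent-4-enoic acid (racemic) | C=CCC(OC)C(=O)O | intermediate
12 | 2-methoxypent-4-enoyl chloride (racemic) | C=CCC(OC)C(=O)Cl | intermediate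
13 | allyl(methoxy)ketene (2-methoxypenta-1,4-dien-1-one) | C=CCC(OC)=C=O | intermediate (not isolated)
14 | (2R,3R,5S)-5-allyl-2-(3,4-dimethoxyphenyl)-5-methoxy-3-methyl-2,3-dihydro-1-benzofuran-6(5H)-one | C=CC[C@]1(OC)C=C2C(=CC1=O)O[C@@H](c1ccc(OC)c(OC)c1)[C@@H]2C | target

**Totals**

Total steps: 6. Longest linear sequence: 4 (steps 1, 2, 3, 6: 1 → 2 → 5 → 8 → 14); the side branch 9 → 11 → 12 is 2 steps.

**Three steps most likely to fail**

Step 6 is the main risk. The cycloaddition is untested with an in-situ alkoxyketene, two terminal alkynes and an ynol ether. Competing paths are uncatalysed [2+2] of 13 with the ynol ether, diyne oligomerisation, ketene dimerisation, the wrong insertion regiochemistry and weak control at C5. Compounds 8 and 14 must also stay below about 60 °C because of sigmatropic pathways.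

Step 3 is the second risk. The benzylic ynol ether 8 is thermally labile (sigmatropic and retro-ene pathways), and KH or dichloroacetylene may attack the free terminal alkyne.

The fallback sets out from 5 and comes back at 8:
- Formylation (formic acetic anhydride, pyridine) gives (1R,2R)-1-(3,4-dimethoxyphenyl)-2-methylbut-3-yn-1-yl formate F1.
- Dibromo-olefination of the formate carbonyl (CBr4, PPh3, CH2Cl2) gives 4-[(1R,2R)-1-[(2,2-dibromoethenyl)oxy]-2-methylbut-3-yn-1-yl]-1,2-dimethoxybenzene F2.
- n-BuLi (3.3 equiv, −78 °C) brings about elimination and lithium–bromine exchange to the dilithio species 7, and a methanol quench gives 8.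

Step 2 is the third risk. Aryl aldehydes give lower anti:syn ratios in allenylzinc additions, and the parent terminal mesylate can erode ee.

The fallback sets out from 3 and comes back at 5:
- Brown anti-crotylboration of 3, using the (E)-crotyldiisopinocampheylborane antipode that gives the 1R,2R product, affords (1R,2R)-1-(3,4-dimethoxyphenyl)-2-methylbut-3-en-1-ol F3.
- Silylation (TBSCl, imidazole, DMF) gives tert-butyl{[(1R,2R)-1-(3,4-dimethoxyphenyl)-2-methylbut-3-en-1-yl]oxy}dimethylsilane F4.
- Ozonolysis (O3, CH2Cl2, −78 °C; PPh3) gives (2S,3R)-3-[(tert-butyldimethylsilyl)oxy]-3-(3,4-dimethoxyphenyl)-2-methylpropanal F5.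
- Ohira–Bestmann homologation (dimethyl (1-diazo-2-oxopropyl)phosphonate, K2CO3, MeOH, 0 °C) gives tert-butyl{[(1R,2R)-1-(3,4-dimethoxyphenyl)-2-methylbut-3-yn-1-yl]oxy}dimethylsilane F6.
- TBAF in THF releases 5.

**Further compounds**

F1 | step 3 | (1R,2R)-1-(3,4-dimethoxyphenyl)-2-methylbut-3-yn-1-yl formate | O=CO[C@@H](c1ccc(OC)c(OC)c1)[C@@H](C#C)C
F2 | step 3 | 4-[(1R,2R)-1-[(2,2-dibromoethenyl)oxy]-2-methylbut-3-yn-1-yl]-1,2-dimethoxybenzene | BrC(Br)=CO[C@@H](c1ccc(OC)c(OC)c1)[C@@H](C#C)C
F3 | step 2 | (1R,2R)-1-(3,4-dimethoxyphenyl)-2-methylbut-3-en-1-ol | O[C@@H](c1ccc(OC)c(OC)c1)[C@@H](C=C)C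
F4 | step 2 | tert-butyl{[(1R,2R)-1-(3,4-dimethoxyphenyl)-2-methylbut-3-en-1-yl]oxy}dimethylsilane | CC(C)(C)[Si](C)(C)O[C@@H](c1ccc(OC)c(OC)c1)[C@@H](C=C)C
F5 | step 2 | (2S,3R)-3-[(tert-butyldimethylsilyl)oxy]-3-(3,4-dimethoxyphenyl)-2-methylpropanal | CC(C)(C)[Si](C)(C)O[C@@H](c1ccc(OC)c(OC)c1)[C@@H](C=O)C
F6 | step 2 | tert-butyl{[(1R,2R)-1-(3,4-dimethoxyphenyl)-2-methylbut-3-yn-1-yl]oxy}dimethylsilane | CC(C)(C)[Si](C)(C)O[C@@H](c1ccc(OC)c(OC)c1)[C@@H](C#C)C
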